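**Strategy.** The ring-fusion bond C3a–C8a (azulene numbering; ring A = cyclopentane, ring B = cycloheptenone) is formed by a one-carbon insertion. C3a is a methine flanked by the two oxygenated carbons C3 and C4, and C8a is quaternary. C3a can therefore arrive as a diazo carbon that adds to a C4 ketone of a cyclohexanone and then accepts C8a in a 1,2-shift. This single operation contracts a six-membered ring to ring A, enlarges the cyclohexanone to ring B and sets the trans fusion. The precursor is a keto aldehyde (converted in the flask to its tosylhydrazone), made by ozonolysis of an isopropyl carbinol derived from a methylated Wieland–Miescher ketone.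

Key step: step 6

Remarks on the chemistry (assumptions):
- The methyl-bearing ring carbon that ends as C6 is carried as a mixture of both epimers in compounds 5 to 19; it becomes sp2 in step 10, and the SMILES leave it undefined.
- (S)-Proline in step 2 fixes the absolute configuration; any shortfall in enantiomeric purity is assumed to be removed by crystallisation of 8 or 10.

Step 1
Reactants: 1 5-methylcyclohexane-1,3-dione; 2 iodomethane
Product: 3 2,5-dimethylcyclohexane-1,3-dione
Conditions: MeI, NaOH, H2O/MeOH, 65 °C
Reagents that add atoms: iodomethane (2), CI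
Why: C-alkylation of the 1,3-dione enolate at the doubly activated C2 with methyl iodide in aqueous base is the standard entry to 2-methyl-1,3-diones and creates no stereocentre of consequence.

Step 2
Reactants: 3 2,5-dimethylcyclohexane-1,3-dione; 4 methyl vinyl ketone
Product: 6 (8aS)-3,8a-dimethyl-3,4,8,8a-tetrahydronaphthalene-1,6(2H,7H)-dione, via triketone 5 (not isolated)
Conditions: MVK, (S)-proline (cat.), DMSO, 35 °C
Reagents that add atoms: methyl vinyl ketone (4), CC(=O)C=C
Why: Michael addition followed by proline-enamine aldol condensation (Hajos–Parrish–Eder–Sauer–Wiechert reaction, a Robinson annulation) differentiates the two enantiotopic ring carbonyls, so the (S)-catalyst should set the angular quaternary carbon as 8aS.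

Step 3
Reactants: 6 the enedione; 7 ethane-1,2-diol
Product: 8 (8'aS)-3',8'a-dimethyl-3',4',8',8'a-tetrahydro-2'H-spiro[[1,3]dioxolane-2,1'-naphthalen]-6'(7'H)-one
Conditions: HOCH2CH2OH, TsOH·H2O (cat.), 4 Å MS, 25 °C
Reagents that add atoms: ethane-1,2-diol (7), OCCO
Why: Acid-catalysed ketalisation is chemoselective for the saturated C1 ketone over the less electrophilic conjugated ketone, which leaves the enone carbonyl as the only one open to step 4.

Step 4
Reactants: 8 the ketal enone; 9 isopropylmagnesium chloride
Product: 10 (6'R,8'aS)-3',8'a-dimethyl-6'-(propan-2-yl)-3',4',6',7',8',8'a-hexahydro-2'H-spiro[[1,3]dioxolane-2,1'-naphthalen]-6'-ol (hydroxyl cis to the angular methyl)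
Conditions: iPrMgCl, CeCl3, THF, −78 to 0 °C
Reagents that add atoms: isopropylmagnesium chloride (9), CC(C)[Mg]Cl
Why: Organocerium 1,2-addition to the enone (CeCl3 suppresses enolisation and conjugate addition) should occur axially on the face opposite the angular methyl, as with steroidal 4-en-3-ones, which places the new hydroxyl cis to that methyl (6'R).

Step 5
Reactants: 10 the tertiary allylic alcohol
Product: 11 (2R)-4-[(6S)-6,9-dimethyl-7-oxo-1,4-dioxaspiro[4.5]decan-6-yl]-2-hydroxy-2-(propan-2-yl)butanal
Conditions: O3, CH2Cl2, −78 °C; then PPh3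
Reagents that add atoms: ozone, [O-][O+]=O
Why: Ozonolysis with reductive work-up cleaves the only C=C bond, giving the ring ketone and an α-hydroxy aldehyde that has no α-hydrogen, and leaves both stereocentres untouched.

Step 6
Reactants: 11 the keto aldehyde
Product: 15 (3R,3aR,8aS)-8,8-(ethylenedioxy)-3-hydroxy-6,8a-dimethyl-3-(propan-2-yl)-2,3,3a,5,6,7,8,8a-octahydroazulen-4(1H)-one, via tosylhydrazone 12 (not isolated), via diazoalkane 13 (not isolated), via diazonium alkoxide betaine 14 (not isolated)
Conditions: TsNHNH2, 4 Å MS, THF, 25 °C; NaH (1 equiv), 0 °C; BnEt3NCl (cat.), 45 °C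
Reagents that add atoms: none
Why: The aldehyde condenses to tosylhydrazone 12, whose sodium salt loses sulfinate (Bamford–Stevens) to give diazoalkane 13; its nucleophilic carbon adds to the neighbouring ring ketone (6-exo-trig) to give betaine 14, and loss of N2 is coupled to a 1,2-shift of the quaternary carbon from the carbinol carbon to the diazonium carbon. The closest known reaction type is the intramolecular diazoalkane–ketone ring enlargement (Tiffeneau–Demjanov or Büchner–Curtius–Schlotterbeck homologation) of ω-diazoalkyl cycloalkanones to fused bicyclic ketones. Ring A closes by contraction of the six-membered betaine ring (C3a–C8a formed, C4–C8a broken), and ring B arises at the same time by one-carbon enlargement of the cyclohexanone. C8a migrates with retention and keeps the configuration from step 2, C3 is untouched, and C3a is set with inversion at the diazonium carbon, whose N2 group should lie equatorial in a chair betaine (isopropyl equatorial, C3 hydroxyl axial and hydrogen-bonded to the alkoxide) because an axial N2 would be 1,3-diaxial to the ketal carbon; this geometry gives the trans fusion. The step needs C8a, which is antiperiplanar to the equatorial C–N2 bond, to migrate in preference to C5, to epoxide closure and to a shift of C2 driven by the C3 hydroxyl; the chair geometry, the alkoxide being the stronger donor and the higher migratory aptitude of the quaternary carbon should secure this, and the ketal leaves a single ketone to be attacked.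

Step 7
Reactants: 15 the β-hydroxy ketone
Product: 16 (3R,3aS,4S,8aS)-8,8-(ethylenedioxy)-6,8a-dimethyl-3-(propan-2-yl)decahydroazulene-3,4-diol
Conditions: Me4NBH(OAc)3, MeCN/AcOH, −30 °C
Reagents that add atoms: none
Why: In this hydroxyl-directed reduction (Evans–Saksena) the C3 hydroxyl exchanges onto boron and delivers hydride intramolecularly to the face of the C4 ketone on which it sits, which should give the 4S alcohol trans to the C3 hydroxyl (anti-1,3-diol).

Step 8
Reactants: 16 the diol; 17 4-acetoxy-3-methoxybenzoic acid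
Product: 18 (3R,3aS,4S,8aS)-8,8-(ethylenedioxy)-3-hydroxy-6,8a-dimethyl-3-(propan-2-yl)decahydroazulen-4-yl 4-acetoxy-3-methoxybenzoate
Conditions: DCC, DMAP (cat.), CH2Cl2, 25 °C
Reagents that add atoms: 4-acetoxy-3-methoxybenzoic acid (17), COc1cc(C(=O)O)ccc1OC(C)=O
Why: Steglich esterification should acylate only the secondary C4 hydroxyl with retention, the tertiary C3 hydroxyl being too hindered and the phenol of the acid being masked as its acetate.

Step 9
Reactants: 18 the ester ketal
Product: 19 (3R,3aS,4S,8aS)-3-hydroxy-6,8a-dimethyl-8-oxo-3-(propan-2-yl)decahydroazulen-4-yl 4-acetoxy-3-methoxybenzoate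
Conditions: aq. HCl (1 M), THF, 25 °C
Reagents that add atoms: water, O
Why: Mild acid hydrolysis of the dioxolane liberates the C8 ketone, and the aryl acetate, the benzoate ester and the tertiary alcohol should tolerate dilute acid at room temperature.

Step 10
Reactants: 19 the saturated ketone
Product: 20 (3R,3aS,4S,8aS)-3-hydroxy-6,8a-dimethyl-8-oxo-3-(propan-2-yl)-1,2,3,3a,4,5,8,8a-octahydroazulen-4-yl 4-acetoxy-3-methoxybenzoate
Conditions: IBX (2-iodoxybenzoic acid), DMSO, 70 °C
Reagents that add atoms: none
Why: IBX-mediated α,β-dehydrogenation through the enol can only proceed toward C7 because C8a is quaternary, which gives the C6–C7 enone and makes both C6 epimers converge.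

Step 11
Reactants: 20 the enone acetate
Product: 21 (3R,3aS,4S,8aS)-3-hydroxy-6,8a-dimethyl-8-oxo-3-(propan-2-yl)-1,2,3,3a,4,5,8,8a-octahydroazulen-4-yl 4-hydroxy-3-methoxybenzoate
Conditions: NH4OAc, MeOH/H2O, 25 °C
Reagents that add atoms: none
Why: Ammonium acetate in aqueous methanol cleaves aryl acetates selectively by transesterification under nearly neutral conditions, which should spare the secondary vanillate ester and the base-sensitive δ-acyloxy enone.

**Compound list**

1 | 5-methylcyclohexane-1,3-dione | CC1CC(=O)CC(=O)C1 | starting material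
2 | iodomethane | CI | starting material
3 | 2,5-dimethylcyclohexane-1,3-dione | CC1CC(=O)C(C)C(=O)C1 | intermediate
4 | methyl vinyl ketone (but-3-en-2-one) | CC(=O)C=C | starting material
5 | 2,5-dimethyl-2-(3-oxobutyl)cyclohexane-1,3-dione (triketone, not isolated) | CC(=O)CCC1(C)C(=O)CC(C)CC1=O | intermediate
6 | (8aS)-3,8a-dimethyl-3,4,8,8a-tetrahydronaphthalene-1,6(2H,7H)-dione (both C3 epimers) | C[C@]12CCC(=O)C=C1CC(C)CC2=O | intermediate
7 | ethane-1,2-diol | OCCO | starting material
8 | (8'aS)-3',8'a-dimethyl-3',4',8',8'a-tetrahydro-2'H-spiro[[1,3]dioxolane-2,1'-naphthalen]-6'(7'H)-one | C[C@]12CCC(=O)C=C1CC(C)CC23OCCO3 | intermediate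
9 | isopropylmagnesium chloride | CC(C)[Mg]Cl | starting material
10 | (6'R,8'aS)-3',8'a-dimethyl-6'-(propan-2-yl)-3',4',6',7',8',8'a-hexahydro-2'H-spiro[[1,3]dioxolane-2,1'-naphthalen]-6'-ol (OH cis to angular CH3) | C[C@]12CC[C@@](O)(C(C)C)C=C1CC(C)CC23OCCO3 | intermediate
11 | (2R)-4-[(6S)-6,9-dimethyl-7-oxo-1,4-dioxaspiro[4.5]decan-6-yl]-2-hydroxy-2-(propan-2-yl)butanal | O=C[C@](O)(C(C)C)CC[C@@]1(C)C(=O)CC(C)CC12OCCO2 | intermediate
12 | (E)-4-methylbenzenesulfonylhydrazone of aldehyde 11 (not isolated) | Cc1ccc(cc1)S(=O)(=O)N/N=C/[C@](O)(C(C)C)CC[C@@]1(C)C(=O)CC(C)CC12OCCO2 | intermediate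
13 | (6S)-6-[(3R)-4-diazo-3-hydroxy-3-(propan-2-yl)butyl]-6,9-dimethyl-1,4-dioxaspiro[4.5]decan-7-one (not isolated) | [N-]=[N+]=C[C@](O)(C(C)C)CC[C@@]1(C)C(=O)CC(C)CC12OCCO2 | intermediate
14 | cis-fused decalin betaine with 4a-oxido, 5-diazonio, 6-hydroxy and 8a-methyl groups all on one face (not isolated) | [O-][C@]12CC(C)CC3(OCCO3)[C@@]1(C)CC[C@@](O)(C(C)C)[C@@H]2[N+]#N | intermediate
15 | (3R,3aR,8aS)-8,8-(ethylenedioxy)-3-hydroxy-6,8a-dimethyl-3-(propan-2-yl)-2,3,3a,5,6,7,8,8a-octahydroazulen-4(1H)-one (trans-fused) | O=C1CC(C)CC2(OCCO2)[C@@]3(C)CC[C@@](O)(C(C)C)[C@H]13 | intermediate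
16 | (3R,3aS,4S,8aS)-8,8-(ethylenedioxy)-6,8a-dimethyl-3-(propan-2-yl)decahydroazulene-3,4-diol | O[C@H]1CC(C)CC2(OCCO2)[C@@]3(C)CC[C@@](O)(C(C)C)[C@H]13 | intermediate
17 | 4-acetoxy-3-methoxybenzoic acid | COc1cc(C(=O)O)ccc1OC(C)=O | starting material
18 | (3R,3aS,4S,8aS)-8,8-(ethylenedioxy)-3-hydroxy-6,8a-dimethyl-3-(propan-2-yl)decahydroazulen-4-yl 4-acetoxy-3-methoxybenzoate | COc1cc(C(=O)O[C@H]2CC(C)CC3(OCCO3)[C@@]4(C)CC[C@@](O)(C(C)C)[C@H]24)ccc1OC(C)=O | intermediate
19 | (3R,3aS,4S,8aS)-3-hydroxy-6,8a-dimethyl-8-oxo-3-(propan-2-yl)decahydroazulen-4-yl 4-acetoxy-3-methoxybenzoate | COc1cc(C(=O)O[C@H]2CC(C)CC(=O)[C@@]3(C)CC[C@@](O)(C(C)C)[C@H]23)ccc1OC(C)=O | intermediate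
20 | (3R,3aS,4S,8aS)-3-hydroxy-6,8a-dimethyl-8-oxo-3-(propan-2-yl)-1,2,3,3a,4,5,8,8a-octahydroazulen-4-yl 4-acetoxy-3-methoxybenzoate | COc1cc(C(=O)O[C@H]2CC(C)=CC(=O)[C@@]3(C)CC[C@@](O)(C(C)C)[C@H]23)ccc1OC(C)=O | intermediate
21 | (3R,3aS,4S,8aS)-3-hydroxy-6,8a-dimethyl-8-oxo-3-(propan-2-yl)-1,2,3,3a,4,5,8,8a-octahydroazulen-4-yl 4-hydroxy-3-methoxybenzoate | COc1cc(C(=O)O[C@H]2CC(C)=CC(=O)[C@@]3(C)CC[C@@](O)(C(C)C)[C@H]23)ccc1O | target

**Total step count:** 11. **Longest linear sequence:** 11 steps (from 1 to 21).

**Steps most likely to fail**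

Step 6 (key step). The diazoalkane may lose N2 before it reaches the ketone. The betaine may instead close to an epoxide. The C3 hydroxyl may drive a shift of C2 in place of C8a. The fallback runs the same 1,2-shift on a sulfonate instead of a diazonium group and sets out from allylic alcohol 10. Hydroxyl-directed syn-dihydroxylation (OsO4, TMEDA, CH2Cl2, −78 °C) on the face of the tertiary hydroxyl should give the all-cis triol F1. Selective sulfonylation of its only secondary hydroxyl (MsCl, Et3N, CH2Cl2, −20 °C) gives the mesylate F2. KOtBu in tBuOH/THF should then trigger the pinacol-type shift of the ring-fusion carbon onto the carbon that bears the equatorial mesylate. This returns to the route at 15.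

Step 4. Facial selectivity of the bulky secondary nucleophile may be poor, and enolisation of the enone may compete. The fallback sets out from ketal enone 8 and installs the group in two operations. Addition of isopropenylmagnesium bromide with CeCl3 (THF, −78 °C), a slimmer sp2 nucleophile with a stronger preference for axial attack, gives the isopropenyl carbinol F3. Hydrogenation with H2 and RhCl(PPh3)3 should reduce only the 1,1-disubstituted alkene and leave the trisubstituted ring alkene. This returns to the route at 10.

Step 7. Ligand exchange at the tertiary hydroxyl may be slow, so that undirected hydride attack from the less hindered face gives the C4 epimer. The fallback uses that outcome and sets out from 15. NaBH4 with CeCl3 in MeOH at −40 °C should attack the face away from the angular methyl and the C3 substituents and give the C4-epimeric diol F4. Mitsunobu esterification of F4 with acid 17 (PPh3, DIAD, toluene) inverts C4. This returns to the route at 18, and step 8 is then not needed.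

**Further compounds**

F1 | step 6 | all-cis triol from 10: 4'a,5',6'-trihydroxy ketal with the three hydroxyls and the 8'a-methyl on one face | C[C@]12CC[C@@](O)(C(C)C)[C@H](O)[C@@]1(O)CC(C)CC23OCCO3
F2 | step 6 | 5'-O-methanesulfonate of triol F1 | C[C@]12CC[C@@](O)(C(C)C)[C@H](OS(C)(=O)=O)[C@@]1(O)CC(C)CC23OCCO3
F3 | step 4 | isopropenyl analogue of 10 (6'-(prop-1-en-2-yl) carbinol, hydroxyl cis to the angular methyl) | C[C@]12CC[C@@](O)(C(C)=C)C=C1CC(C)CC23OCCO3
F4 | step 7 | (3R,3aS,4R,8aS)-8,8-(ethylenedioxy)-6,8a-dimethyl-3-(propan-2-yl)decahydroazulene-3,4-diol (C4 epimer of 16) | O[C@@H]1CC(C)CC2(OCCO2)[C@@]3(C)CC[C@@](O)(C(C)C)[C@H]13
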